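**Strategy**

Everything rests on the C4–C4a acyl–aryl disconnection of ring C, made at the chromone level before C2 bears its aryl group. The key step is a Friedel–Crafts ring closure of (E)-3-(3,5-dimethoxy-2-prenylphenoxy)acrylic acid: through its acid chloride, the O1-stabilised acyl cation loses its C2=C3 geometry, turns cisoid and is attacked by C4a of ring A, the C–H ortho to O1 and the C5 methoxy group and para to the C7 methoxy group. One operation thus builds the pyranone with its C2=C3 bond; the precursor is achiral, so nothing stereogenic meets acid. A ligand-controlled Pd-catalysed conjugate addition of the B-ring boronic acid then sets (2S)-C2 last, without protecting groups.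

Key step: step 3

Assumptions: (i) the target is the (2S)-flavanone, C2 being its only stereocentre; (ii) salts formed by deprotonation (phenoxides, carboxylates) are treated as ionised forms of the numbered compounds; (iii) 1, 2, 4, 9 and all reagents, including both enantiomers of the t-BuPyOx ligand, are taken as commercially available.

**Route**

Step 1
Reactants: 1 3,5-dimethoxyphenol; 2 prenyl bromide (1-bromo-3-methylbut-2-ene)
Product: 3 3,5-dimethoxy-2-(3-methylbut-2-en-1-yl)phenol
Conditions: NaH (1.05 equiv), toluene, 0 °C; then 2 (1.0 equiv), 0 °C → rt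
Reagents that add atoms: none
Why: ortho-C-alkylation of a sodium phenoxide in a non-polar solvent, in which the tight O–Na ion pair directs SN2 attack of an ortho carbon (the two are equivalent in 1) on the primary allylic bromide, so the linear prenyl group should be placed next to the OH, with the O-prenyl ether and the C4 isomer as the separable side products to be expected.

Step 2
Reactants: 3 3,5-dimethoxy-2-(3-methylbut-2-en-1-yl)phenol; 4 methyl propiolate
Product: 6 (2E)-3-[3,5-dimethoxy-2-(3-methylbut-2-en-1-yl)phenoxy]prop-2-enoic acid, via methyl (E)-3-aryloxyacrylate 5 (not isolated)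
Conditions: DABCO (10 mol%), THF, 0 °C → rt; then LiOH·H2O (3 equiv), H2O/MeOH, rt; 1 M HCl to pH 3 at 0 °C
Reagents that add atoms: water (from aqueous LiOH), O
Why: amine-catalysed oxa-Michael addition of the phenol to the propiolate (through the β-ammonium acrylate) should give the (E)-β-aryloxyacrylate 5, whose methyl ester is then saponified in the same flask, hydroxide attacking the ester carbonyl of this vinylogous carbonate faster than C-β.

Step 3
Reactants: 6 (2E)-3-[3,5-dimethoxy-2-(3-methylbut-2-en-1-yl)phenoxy]prop-2-enoic acid
Product: 8 5,7-dimethoxy-8-(3-methylbut-2-en-1-yl)-4H-chromen-4-one, via (E)-3-aryloxyacryloyl chloride 7 (not isolated)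
Conditions: 1-chloro-N,N,2-trimethylprop-1-en-1-amine (1.1 equiv), CH2Cl2, 0 °C → rt; then 2,6-di-tert-butyl-4-methylpyridine (1.2 equiv), SnCl4 (1.2 equiv), CH2Cl2 (0.02 M), −78 → 0 °C; aq. NaHCO3
Reagents that add atoms: 1-chloro-N,N,2-trimethylprop-1-en-1-amine, CC(C)=C(Cl)N(C)C (its chlorine is carried by intermediate 7 only)
Why: The chloroenamine converts 6 into acid chloride 7 without releasing HCl, and SnCl4 ionises 7 to a β-aryloxyacryloyl cation, a vinylogous oxocarbenium ion (ArO+=CH–CH=C=O) whose C2–C3 bond has little double-bond character, so the E form rotates to the cisoid form (reversible chloride addition to C2 is a second path), C4a attacks the acyl carbon and the hindered pyridine takes the proton of the σ-complex. The closest known reaction type is the Friedel–Crafts cyclisation of (E)-3-aryloxyacrylic acids to chromones, run through the acid chloride with a Lewis acid or in strong protic acid. The pyranone ring closes in a 6-exo mode, the arene π system attacking the acyl carbon with the C=O bond outside the new ring. No stereocentre is formed; what the step has to converge is the alkene geometry, and because the ring is closed before C2 carries an aryl group, no benzylic C2–O1 bond or stereocentre is exposed to the electrophilic medium. The selectivity needed is C4a over the still more electron-rich C6 and over the prenyl alkene: the O1–C2=C3 tether brings the acyl carbon within reach of C4a only (C8 is blocked), high dilution disfavours intermolecular acylation at C6, and the aprotic generation of 7 together with the proton scavenger should keep the trisubstituted alkene from hydrochlorination or cation cyclisation. The C4 carbonyl of 8 then deactivates ring A, so a second acylation is not expected.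

Step 4
Reactants: 8 5,7-dimethoxy-8-(3-methylbut-2-en-1-yl)-4H-chromen-4-one; 9 (3-hydroxy-4-methoxyphenyl)boronic acid
Product: 10 (2S)-2-(3-hydroxy-4-methoxyphenyl)-5,7-dimethoxy-8-(3-methylbut-2-en-1-yl)-2,3-dihydro-4H-chromen-4-one
Conditions: Pd(OCOCF3)2 (5 mol%), (R)-t-BuPyOx (6 mol%), NH4PF6 (30 mol%), H2O (5 equiv), 9 (2 equiv), ClCH2CH2Cl, 60 °C
Reagents that add atoms: none
Why: Pd(II)/pyridine-oxazoline-catalysed asymmetric conjugate addition of an arylboronic acid to a chromone (transmetalation, enantioface-selective aryl insertion at C2, protonolysis of the palladium enolate by water) should set C2 under ligand control in a neutral to weakly acidic medium that spares the free phenol, the prenyl group and the new stereocentre; the (R)-ligand is chosen because the (S)-ligand is known to give (R)-β-aryl ketones from cyclic enones, which maps onto (2R) for a chromone, and this sense is to be confirmed by chiroptical comparison, the antipodal ligand being the remedy if it is reversed.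

**Compound list**

1 | 3,5-dimethoxyphenol | COc1cc(O)cc(OC)c1 | starting material
2 | prenyl bromide (1-bromo-3-methylbut-2-ene) | CC(C)=CCBr | starting material
3 | 3,5-dimethoxy-2-(3-methylbut-2-en-1-yl)phenol | COc1cc(O)c(CC=C(C)C)c(OC)c1 | intermediate
4 | methyl propiolate | C#CC(=O)OC | starting material
5 | methyl (2E)-3-[3,5-dimethoxy-2-(3-methylbut-2-en-1-yl)phenoxy]prop-2-enoate | COC(=O)/C=C/Oc1cc(OC)cc(OC)c1CC=C(C)C | intermediate (not isolated)
6 | (2E)-3-[3,5-dimethoxy-2-(3-methylbut-2-en-1-yl)phenoxy]prop-2-enoic acid | OC(=O)/C=C/Oc1cc(OC)cc(OC)c1CC=C(C)C | intermediate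
7 | (2E)-3-[3,5-dimethoxy-2-(3-methylbut-2-en-1-yl)phenoxy]prop-2-enoyl chloride | ClC(=O)/C=C/Oc1cc(OC)cc(OC)c1CC=C(C)C | intermediate (not isolated)
8 | 5,7-dimethoxy-8-(3-methylbut-2-en-1-yl)-4H-chromen-4-one | COc1cc(OC)c2c(c1CC=C(C)C)occc2=O | intermediate
9 | (3-hydroxy-4-methoxyphenyl)boronic acid | COc1ccc(B(O)O)cc1O | starting material
10 | (2S)-2-(3-hydroxy-4-methoxyphenyl)-5,7-dimethoxy-8-(3-methylbut-2-en-1-yl)-2,3-dihydro-4H-chromen-4-one | COc1ccc([C@@H]2CC(=O)c3c(OC)cc(OC)c(CC=C(C)C)c3O2)cc1O | target

Total step count: 4
Longest linear sequence: 4 steps (1 → 3 → 6 → 8 → 10)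

**Steps most likely to fail**

Step 3 (key step). The E-configured acyl cation may fail to reach the cisoid geometry, or to attack C4a, below the temperature at which tin- or proton-induced hydrochlorination or cyclisation of the prenyl side chain sets in. The fallback sets out from 3 and returns at 8. It closes the same C4–C4a bond at the saturated oxidation level, where no alkene geometry is involved and no Lewis acid is needed. Phenoxide opening of β-propiolactone by 3 (t-BuOK, THF, 0 °C → rt) should give 3-[3,5-dimethoxy-2-(3-methylbut-2-en-1-yl)phenoxy]propanoic acid F1. Trifluoroacetic anhydride in CH2Cl2 at 0 °C converts F1 into the mixed trifluoroacetic anhydride F2, which is not isolated and should acylate C4a to give 5,7-dimethoxy-8-(3-methylbut-2-en-1-yl)chroman-4-one F3. Dehydrogenation of F3 with IBX and 4-methoxypyridine N-oxide in DMSO at rt should then give chromone 8.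

Step 4. Aryl insertion into the electron-rich, vinylogous-ester C2=C3 bond may be slow (with protodeboronation of 9 competing), or the facial discrimination may be insufficient. The fallback sets out from 8 and returns at 10. It gives up catalyst control in favour of resolution. An achiral rhodium(I) catalyst ([Rh(OH)(cod)]2, dioxane/H2O, 60 °C) should add 9 to 8 to give racemic 2-(3-hydroxy-4-methoxyphenyl)-5,7-dimethoxy-8-(3-methylbut-2-en-1-yl)chroman-4-one F4. Preparative chromatography on a chiral stationary phase separates 10 from (2R)-2-(3-hydroxy-4-methoxyphenyl)-5,7-dimethoxy-8-(3-methylbut-2-en-1-yl)chroman-4-one F5, which can be returned to F4 by base-mediated equilibration at C2 (cat. DBU) and recycled.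

Step 1. The ambident phenoxide may show poor site selectivity (O-alkylation, attack at C4, double alkylation). The fallback sets out from 1 and returns at 3. It delivers the prenyl group by a [3,3] shift that can only reach an ortho carbon. O-Alkylation of 1 with 3-chloro-3-methylbut-1-yne (K2CO3, KI, cat. CuI, acetone, reflux) should give 1,3-dimethoxy-5-[(2-methylbut-3-yn-2-yl)oxy]benzene F6. Semi-hydrogenation (H2, Pb-poisoned Pd/CaCO3, quinoline, EtOAc) should give 1,3-dimethoxy-5-[(2-methylbut-3-en-2-yl)oxy]benzene F7. Aromatic Claisen rearrangement of F7 (N,N-diethylaniline, 130–160 °C) should give 3 after tautomerisation, the two ortho positions being equivalent.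

**Further compounds**

F1 | step 3 | 3-[3,5-dimethoxy-2-(3-methylbut-2-en-1-yl)phenoxy]propanoic acid | COc1cc(OCCC(=O)O)c(CC=C(C)C)c(OC)c1
F2 | step 3 | 3-[3,5-dimethoxy-2-(3-methylbut-2-en-1-yl)phenoxy]propanoic trifluoroacetic anhydride | COc1cc(OCCC(=O)OC(=O)C(F)(F)F)c(CC=C(C)C)c(OC)c1
F3 | step 3 | 5,7-dimethoxy-8-(3-methylbut-2-en-1-yl)chroman-4-one | COc1cc(OC)c2c(c1CC=C(C)C)OCCC2=O
F4 | step 4 | racemic 2-(3-hydroxy-4-methoxyphenyl)-5,7-dimethoxy-8-(3-methylbut-2-en-1-yl)chroman-4-one | COc1ccc(C2CC(=O)c3c(OC)cc(OC)c(CC=C(C)C)c3O2)cc1O
F5 | step 4 | (2R)-2-(3-hydroxy-4-methoxyphenyl)-5,7-dimethoxy-8-(3-methylbut-2-en-1-yl)chroman-4-one | COc1ccc([C@H]2CC(=O)c3c(OC)cc(OC)c(CC=C(C)C)c3O2)cc1O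
F6 | step 1 | 1,3-dimethoxy-5-[(2-methylbut-3-yn-2-yl)oxy]benzene | COc1cc(OC)cc(OC(C)(C)C#C)c1
F7 | step 1 | 1,3-dimethoxy-5-[(2-methylbut-3-en-2-yl)oxy]benzene | COc1cc(OC)cc(OC(C)(C)C=C)c1
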